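Follow the solid.

solid substrate 1.5 M; gas phase 200 mM (held); time 8.0 h

* the target standing at 8.0 h, as a percentage of the solid substrate charged
* the change that raises the amount of target at 8.0 h, in percent of the solid substrate charged most ("none" if none brings more than 2 percentage points) (elm / cedar / oak / maple / none)
* amount of target at 8.0 h, in percent of the solid substrate charged, after maple

- percent here means solid substrate units held: one side product counts as two
- solid substrate is a solid; its amount is given per volume of the solution
- at the start none of the gas is dissolved
- at the start none of the solid substrate is in solution
- run time (flask): 8.0 h

- elm: doubling the solubility in step 5, all else as stated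
- cedar: doubling the saturation concentration of gas phase, all else as stated
- oak: doubling the dissolution coefficient of step 5, all else as stated
- maple: doubling the transfer coefficient of step 1, all else as stated

    gas phase ⇌ dissolved gas, rate k1*(csat - [dissolved gas]) (k1 = 0.00131 s⁻¹, csat = 200 mM)
    starting material + dissolved gas → target (k2 = 0.00153 M⁻¹ s⁻¹)
    target ⇌ isomer of the product (K3 = 2.61, k3 = 5.01 × 10⁻⁵ s⁻¹)
    starting material + target → side product (k4 = 2.32 × 10⁻⁴ M⁻¹ s⁻¹)
    solid substrate ⇌ starting material, rate k5*(cs5 - [starting material]) while solid is left; crystals form when [starting material] > cs5 (cs5 = 0.31 M, k5 = 4.90 × 10⁻⁵ s⁻¹)

I wrote the balance of starting material. The gas is held, so the solid substrate must supply every unit of target. The solid enters fastest while the solution is empty, at 4.90 × 10⁻⁵ s⁻¹ times 0.31 M, which is 0.0547 M h⁻¹. Gas crosses at up to 0.943 M h⁻¹, which is 17.2 times that rate, so I took dissolving as the rate-limiting step. Over 8.0 h the solid's rate gives 0.437 M, or 29.2% of this charge: the most that can enter a solution kept empty, the dissolving ceiling. While solid is left, the size of the charge does not enter it. I expected target to stay under that ceiling and maple to bring little. Elm and oak each double the ceiling, and I could not part them. My reckoning stopped there.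

The forecast said 11.7%, elm as the best change, and 11.9% after maple: “Dissolution of the solid is the bottleneck”.

The simulation gave 11.6% and elm as the best change, gaining 8.4 percentage points against 6.7 points for oak. Maple gave 11.7%, a gain of 0.086 points.

In the flask, dissolving ran throughout while solid substrate stood, with half its turnover done by 3.96 h and 74.4% still solid at 8.00 h. At that time [dissolved gas] stood at 0.191 M, and the step to target had turned over 21.2% in the flask. The flask dissolved 0.384 M, which is 87.9% of the ceiling. A neighbour flask, charged with 0.90 M of solid substrate, has the same ceiling, 48.6% of its charge, and it dissolved 42.7% of its charge.

(The rate constants are invented; the rest is arithmetic.)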